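## Retrosynthetic overview

1. Target 15 ⇐ one global hydrogenolysis of the fully protected dimer 14 (thirteen benzyl ethers, one diphenylmethylene ketal, one C8–Br).
2. 14 ⇐ C4(upper)–C6(lower) bond by a nickel-catalysed reductive cross-electrophile coupling. The C4 benzylic ether 3 is reduced in situ to a flavan-4-yl radical/nickel species, so C4 (normally the cationic centre) acts as the nucleophile towards aryl iodide 12. C4 (β) is set here.
3. 3 ⇐ (−)-epicatechin 1 (benzylation, DDQ oxidation at C4). 12 ⇐ (−)-epigallocatechin 4 (ring-B ketal, ring-A benzylation via a transient dibromide, double galloylation, C8–Br then C6–I).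
4. No carbocycle or pyran ring is built: rings A, B and C of both halves and their four stereocentres come from the natural catechins. The only ring formed is the protecting ketal (step 3).

Assumption: positions 3' and 5' of ring B of epigallocatechin are equivalent, so the hydroxyl left free by the ketal is called 3'; compounds 1, 4 and 9 are bought.

## Route

Step 1
Reactants: 1 (−)-epicatechin
Product: 2 3,5,7,3',4'-penta-O-benzyl-(−)-epicatechin
Conditions: NaH (6.5 equiv), BnBr (6.5 equiv), Bu4NI (cat.), DMF, 0 °C to rt, Ar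
Reagents that add atoms: benzyl bromide, BrCc1ccccc1
Why: Williamson etherification of the four phenols and the secondary alcohol; no stereocentre is touched.

Step 2
Reactants: 2 3,5,7,3',4'-penta-O-benzyl-(−)-epicatechin
Product: 3 (2R,3R,4S)-3,5,7,3',4'-penta-O-benzyl-4β-(2-ethoxyethoxy)epicatechin
Conditions: DDQ (2 equiv), 2-ethoxyethanol (5 equiv), CH2Cl2, rt
Reagents that add atoms: 2-ethoxyethanol, CCOCCO
Why: DDQ benzylic C–H oxidation (hydride abstraction at C4, para and ortho to the ring-A ether oxygens) gives a quinone-methide-type cation that the alcohol traps anti to the 3-O-benzyl group; the C4 configuration is erased again in step 10, so a minor 4α epimer is harmless.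

Step 3
Reactants: 4 (−)-epigallocatechin
Product: 5 4',5'-O-(diphenylmethylene)-(−)-epigallocatechin
Conditions: Ph2CCl2 (1.3 equiv), K2CO3 (2.6 equiv), MeCN, rt, Ar
Reagents that add atoms: dichlorodiphenylmethane, ClC(Cl)(c1ccccc1)c1ccccc1
Why: catechol ketalisation: only two vicinal ring-B hydroxyls can close the five-membered 2,2-diphenyl-1,3-dioxole, which sets exactly one ring-B hydroxyl (3') apart from its two neighbours.

Step 4
Reactants: 5 4',5'-O-(diphenylmethylene)-(−)-epigallocatechin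
Product: 6 6,8-dibromo-4',5'-O-(diphenylmethylene)epigallocatechin
Conditions: NBS (2.05 equiv), THF, −40 to 0 °C, dark
Reagents that add atoms: N-bromosuccinimide, O=C1CCC(=O)N1Br
Why: electrophilic aromatic bromination fills both free positions of the phloroglucinol-type ring A (far more nucleophilic than ring B), which lowers the pKa of the 7- and 5-OH to about 6.5 and 8 and so separates them from the 3'-OH (about 10).

Step 5
Reactants: 6 6,8-dibromo-4',5'-O-(diphenylmethylene)epigallocatechin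
Product: 7 5,7-di-O-benzyl-6,8-dibromo-4',5'-O-(diphenylmethylene)epigallocatechin
Conditions: BnBr (2.2 equiv), KHCO3 (3 equiv), DMF, 40 °C
Reagents that add atoms: benzyl bromide, BrCc1ccccc1
Why: acidity-controlled Williamson etherification: hydrogen carbonate deprotonates only the two ortho-bromophenols of ring A (as in the selective alkylation of the most acidic phenol of gallate esters), the 3'-OH and 3-OH stay free, and the bromines also rule out C-benzylation.

Step 6
Reactants: 7 5,7-di-O-benzyl-6,8-dibromo-4',5'-O-(diphenylmethylene)epigallocatechin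
Product: 8 5,7-di-O-benzyl-4',5'-O-(diphenylmethylene)epigallocatechin
Conditions: Pd(PPh3)4 (5 mol %), HCO2Na (5 equiv), DMF, 90 °C
Reagents that add atoms: none
Why: palladium-catalysed transfer hydrodehalogenation with formate removes both auxiliary bromines (regio-defined halogens return in steps 8 and 9), and a homogeneous zerovalent palladium catalyst leaves benzyl ethers and the ketal intact.

Step 7
Reactants: 8 5,7-di-O-benzyl-4',5'-O-(diphenylmethylene)epigallocatechin, 9 3,4,5-tris(benzyloxy)benzoic acid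
Product: 10 5,7-di-O-benzyl-4',5'-O-(diphenylmethylene)epigallocatechin 3,3'-bis-O-[3,4,5-tris(benzyloxy)benzoate]
Conditions: 9 (2.6 equiv), DCC (2.8 equiv), DMAP (0.5 equiv), CH2Cl2, rt
Reagents that add atoms: none
Why: Steglich esterification acylates the only two free hydroxyls (phenolic 3'-OH and axial 3-OH) with retention at C3.

Step 8
Reactants: 10 5,7-di-O-benzyl-4',5'-O-(diphenylmethylene)epigallocatechin 3,3'-bis-O-[3,4,5-tris(benzyloxy)benzoate]
Product: 11 8-bromo-5,7-di-O-benzyl-4',5'-O-(diphenylmethylene)epigallocatechin 3,3'-bis-O-[3,4,5-tris(benzyloxy)benzoate]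
Conditions: NBS (1.05 equiv), CH2Cl2, −78 °C to rt
Reagents that add atoms: N-bromosuccinimide, O=C1CCC(=O)N1Br
Why: electrophilic aromatic bromination: in 5,7-di-O-benzylflavans C8 reacts first (C6 lies between two benzyloxy groups) and the acylated ring B and galloyl rings are far less nucleophilic, so the bromine blocks C8 and leaves C6 as the only site for the next halogen.

Step 9
Reactants: 11 8-bromo-5,7-di-O-benzyl-4',5'-O-(diphenylmethylene)epigallocatechin 3,3'-bis-O-[3,4,5-tris(benzyloxy)benzoate]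
Product: 12 8-bromo-6-iodo-5,7-di-O-benzyl-4',5'-O-(diphenylmethylene)epigallocatechin 3,3'-bis-O-[3,4,5-tris(benzyloxy)benzoate]
Conditions: NIS (1.3 equiv), CF3CO2H (0.3 equiv), CH2Cl2/MeCN, 0 °C to rt, dark
Reagents that add atoms: N-iodosuccinimide, O=C1CCC(=O)N1I
Why: acid-activated electrophilic aromatic iodination at C6, the only position left on ring A.

Step 10
Reactants: 3 (2R,3R,4S)-3,5,7,3',4'-penta-O-benzyl-4β-(2-ethoxyethoxy)epicatechin (1.8 equiv), 12 8-bromo-6-iodo-5,7-di-O-benzyl-4',5'-O-(diphenylmethylene)epigallocatechin 3,3'-bis-O-[3,4,5-tris(benzyloxy)benzoate]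
Product: 14 3,5,7,3',4'-penta-O-benzylepicatechin-(4β→6)-[5,7-di-O-benzyl-8-bromo-4',5'-O-(diphenylmethylene)epigallocatechin 3,3'-bis-O-(3,4,5-tris(benzyloxy)benzoate)], via 4-chloroflavan 13 (not isolated)
Conditions: NiBr2(dme) (20 mol %), 4,4'-di-tert-butyl-2,2'-bipyridine (24 mol %), Zn (3 equiv), TMSCl (2.2 equiv, slow addition), DMA/THF, 0 °C to rt
Reagents that add atoms: none
Why: Proposed new method: TMSCl ionises the acetal-like C4 ether of 3 (its cation is stabilised by the 5-, 7- and ring oxygens) to chloride 13, zerovalent nickel adds into the C6–I bond of 12 (far faster than into the flanked C8–Br bond), low-valent nickel turns 13 into the C4 benzylic radical, so that C4, normally the cationic centre of flavan chemistry, reacts as a flavan-4-yl anion equivalent and two electrophilic carbons are joined with Zn as terminal reductant, and the aryl–nickel species captures this planar radical on the β-face, anti to the pseudo-axial 3-O-benzyl group and the 2-aryl group, so that reductive elimination gives the 4β (3,4-trans) C4–C6 bond with the regiochemistry fixed by the iodine; closest known reaction type: nickel-catalysed reductive cross-electrophile coupling of secondary benzylic chlorides, and of acetals activated in situ by TMSCl, with aryl iodides.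

Step 11
Reactants: 14 3,5,7,3',4'-penta-O-benzylepicatechin-(4β→6)-[5,7-di-O-benzyl-8-bromo-4',5'-O-(diphenylmethylene)epigallocatechin 3,3'-bis-O-(3,4,5-tris(benzyloxy)benzoate)]
Product: 15 (−)-epicatechin-(4β→6)-(−)-epigallocatechin 3,3'-di-O-gallate
Conditions: H2 (1 atm), Pd(OH)2/C, NaOAc (1.1 equiv), THF/H2O 9:1, rt; Sephadex LH-20
Reagents that add atoms: none
Why: hydrogenolysis cleaves the thirteen benzyl ethers, the diphenylmethylene ketal and the aryl C–Br bond in one operation, the acetate buffering the HBr so that neither the acid-labile interflavan bond nor the two gallate esters suffer; no stereocentre is touched.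

## Compound list

1 | (−)-epicatechin, (2R,3R) | O[C@@H]1Cc2c(O)cc(O)cc2O[C@@H]1c1ccc(O)c(O)c1 | starting material
2 | 3,5,7,3',4'-penta-O-benzyl-(−)-epicatechin, (2R,3R) | C1c2c(OCc3ccccc3)cc(OCc3ccccc3)cc2O[C@H](c2ccc(OCc3ccccc3)c(OCc3ccccc3)c2)[C@@H]1OCc1ccccc1 | intermediate
3 | (2R,3R,4S)-3,5,7,3',4'-penta-O-benzyl-4β-(2-ethoxyethoxy)epicatechin (4-OR trans to 3-OBn) | CCOCCO[C@H]1c2c(OCc3ccccc3)cc(OCc3ccccc3)cc2O[C@H](c2ccc(OCc3ccccc3)c(OCc3ccccc3)c2)[C@@H]1OCc1ccccc1 | intermediate
4 | (−)-epigallocatechin, (2R,3R) | O[C@@H]1Cc2c(O)cc(O)cc2O[C@@H]1c1cc(O)c(O)c(O)c1 | starting material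
5 | 4',5'-O-(diphenylmethylene)-(−)-epigallocatechin (free 3-, 5-, 7- and 3'-OH), (2R,3R) | Oc1cc([C@H]2Oc3cc(O)cc(O)c3C[C@H]2O)cc2OC(c3ccccc3)(c3ccccc3)Oc12 | intermediate
6 | 6,8-dibromo-4',5'-O-(diphenylmethylene)epigallocatechin | Oc1cc([C@H]2Oc3c(Br)c(O)c(Br)c(O)c3C[C@H]2O)cc2OC(c3ccccc3)(c3ccccc3)Oc12 | intermediate
7 | 5,7-di-O-benzyl-6,8-dibromo-4',5'-O-(diphenylmethylene)epigallocatechin | Oc1cc([C@H]2Oc3c(Br)c(OCc4ccccc4)c(Br)c(OCc4ccccc4)c3C[C@H]2O)cc2OC(c3ccccc3)(c3ccccc3)Oc12 | intermediate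
8 | 5,7-di-O-benzyl-4',5'-O-(diphenylmethylene)epigallocatechin (free 3- and 3'-OH) | Oc1cc([C@H]2Oc3cc(OCc4ccccc4)cc(OCc4ccccc4)c3C[C@H]2O)cc2OC(c3ccccc3)(c3ccccc3)Oc12 | intermediate
9 | 3,4,5-tris(benzyloxy)benzoic acid | OC(=O)c1cc(OCc2ccccc2)c(OCc2ccccc2)c(OCc2ccccc2)c1 | starting material
10 | 5,7-di-O-benzyl-4',5'-O-(diphenylmethylene)epigallocatechin 3,3'-bis-O-[3,4,5-tris(benzyloxy)benzoate], (2R,3R) | O=C(Oc1cc([C@H]2Oc3cc(OCc4ccccc4)cc(OCc4ccccc4)c3C[C@H]2OC(=O)c2cc(OCc3ccccc3)c(OCc3ccccc3)c(OCc3ccccc3)c2)cc2OC(c3ccccc3)(c3ccccc3)Oc12)c1cc(OCc2ccccc2)c(OCc2ccccc2)c(OCc2ccccc2)c1 | intermediate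
11 | 8-bromo derivative of 10 (Br at C8, H at C6) | O=C(Oc1cc([C@H]2Oc3c(Br)c(OCc4ccccc4)cc(OCc4ccccc4)c3C[C@H]2OC(=O)c2cc(OCc3ccccc3)c(OCc3ccccc3)c(OCc3ccccc3)c2)cc2OC(c3ccccc3)(c3ccccc3)Oc12)c1cc(OCc2ccccc2)c(OCc2ccccc2)c(OCc2ccccc2)c1 | intermediate
12 | 8-bromo-6-iodo derivative of 10 (Br at C8, I at C6) | O=C(Oc1cc([C@H]2Oc3c(Br)c(OCc4ccccc4)c(I)c(OCc4ccccc4)c3C[C@H]2OC(=O)c2cc(OCc3ccccc3)c(OCc3ccccc3)c(OCc3ccccc3)c2)cc2OC(c3ccccc3)(c3ccccc3)Oc12)c1cc(OCc2ccccc2)c(OCc2ccccc2)c(OCc2ccccc2)c1 | intermediate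
13 | 4-chloro-3,5,7,3',4'-penta-O-benzylepicatechin (both C4 epimers; 2-aryl and 3-OBn cis as in 2) | ClC1c2c(OCc3ccccc3)cc(OCc3ccccc3)cc2O[C@H](c2ccc(OCc3ccccc3)c(OCc3ccccc3)c2)[C@@H]1OCc1ccccc1 | intermediate
14 | 3,5,7,3',4'-penta-O-benzylepicatechin-(4β→6)-[5,7-di-O-benzyl-8-bromo-4',5'-O-(diphenylmethylene)epigallocatechin 3,3'-bis-O-(3,4,5-tris(benzyloxy)benzoate)]; upper unit 2-aryl α, 3-OBn α, C4–C6 bond β | O=C(Oc1cc([C@H]2Oc3c(Br)c(OCc4ccccc4)c([C@H]4c5c(OCc6ccccc6)cc(OCc6ccccc6)cc5O[C@H](c5ccc(OCc6ccccc6)c(OCc6ccccc6)c5)[C@@H]4OCc4ccccc4)c(OCc4ccccc4)c3C[C@H]2OC(=O)c2cc(OCc3ccccc3)c(OCc3ccccc3)c(OCc3ccccc3)c2)cc2OC(c3ccccc3)(c3ccccc3)Oc12)c1cc(OCc2ccccc2)c(OCc2ccccc2)c(OCc2ccccc2)c1 | intermediate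
15 | (−)-epicatechin-(4β→6)-(−)-epigallocatechin 3,3'-di-O-gallate; upper unit (2R,3R,4S), lower unit (2R,3R) | O=C(Oc1cc([C@H]2Oc3cc(O)c([C@H]4c5c(O)cc(O)cc5O[C@H](c5ccc(O)c(O)c5)[C@@H]4O)c(O)c3C[C@H]2OC(=O)c2cc(O)c(O)c(O)c2)cc(O)c1O)c1cc(O)c(O)c(O)c1 | target

## Step count and risks

Total: 11 steps. Longest linear sequence: 9 steps (4 → 15, steps 3 to 11).

Most likely to fail:

Step 10 (the coupling). The aryl iodide carries two ortho benzyloxy groups, the benzylic partner is secondary and crowded, and any free C4 cation can alkylate ring A of a second molecule of 3. Fallback: leave out the iodination and set out from bromide 11 and ether 3. With TMSOTf (0.2 equiv) in CH2Cl2 at −78 °C the C4 cation from 3 alkylates ring A of 11 in a Friedel–Crafts reaction. Because C8 carries bromine the only free position is C6, and attack anti to the 3-O-benzyl group gives the 4β bond, so the route is rejoined directly at 14. This fallback makes no compound outside the list (F0).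

Step 5 (benzylation controlled by acidity). The gap between the 5-OH (about 8) and the 3'-OH (about 10) is the narrow one, and some 3'-O-benzylation would be hard to separate. Fallback: set out from 6 and use size instead of acidity. TBDPSCl/imidazole in DMF silylates only the 3'-OH, which has a free ortho position, whereas both ring-A phenols are flanked on each side (Br/Br and Br/C4a); this gives the 3'-O-(tert-butyldiphenylsilyl) ether F1. BnBr/K2CO3 in acetone then benzylates both ring-A phenols to give the 5,7-di-O-benzyl-3'-O-silyl dibromide F2. TBAF buffered with AcOH removes the silyl group and the route is rejoined at 7.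

Step 11 (one-pot loss of benzyl groups, ketal and bromine). HBr is formed next to an acid-labile interflavan bond, and any base strong enough to trap it can move the 3'-O-galloyl group to the freed 4'-OH. Fallback: set out from 14 and take off the halogen first. Pd(PPh3)4/HCO2Na in DMF (as in step 6) gives the bromine-free protected dimer F3, which is then hydrogenolysed over Pd(OH)2/C in THF/H2O without any additive; the route is rejoined at 15.

Further compounds
F0 | step 10 | none | none
F1 | step 5 | 6,8-dibromo-3'-O-(tert-butyldiphenylsilyl)-4',5'-O-(diphenylmethylene)epigallocatechin | CC(C)(C)[Si](c1ccccc1)(c1ccccc1)Oc1cc([C@H]2Oc3c(Br)c(O)c(Br)c(O)c3C[C@H]2O)cc2OC(c3ccccc3)(c3ccccc3)Oc12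
F2 | step 5 | 5,7-di-O-benzyl-6,8-dibromo-3'-O-(tert-butyldiphenylsilyl)-4',5'-O-(diphenylmethylene)epigallocatechin | CC(C)(C)[Si](c1ccccc1)(c1ccccc1)Oc1cc([C@H]2Oc3c(Br)c(OCc4ccccc4)c(Br)c(OCc4ccccc4)c3C[C@H]2O)cc2OC(c3ccccc3)(c3ccccc3)Oc12
F3 | step 11 | 3,5,7,3',4'-penta-O-benzylepicatechin-(4β→6)-[5,7-di-O-benzyl-4',5'-O-(diphenylmethylene)epigallocatechin 3,3'-bis-O-(3,4,5-tris(benzyloxy)benzoate)] | O=C(Oc1cc([C@H]2Oc3cc(OCc4ccccc4)c([C@H]4c5c(OCc6ccccc6)cc(OCc6ccccc6)cc5O[C@H](c5ccc(OCc6ccccc6)c(OCc6ccccc6)c5)[C@@H]4OCc4ccccc4)c(OCc4ccccc4)c3C[C@H]2OC(=O)c2cc(OCc3ccccc3)c(OCc3ccccc3)c(OCc3ccccc3)c2)cc2OC(c3ccccc3)(c3ccccc3)Oc12)c1cc(OCc2ccccc2)c(OCc2ccccc2)c(OCc2ccccc2)c1
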